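## Retrosynthetic overview
1. Target 11 ⇐ 10 ⇐ 9: O-acetylation late in the route, then one buffered fluoride step that removes all three phenolic silyl groups.
2. 9 ⇐ 8: the C3–O bond comes from a C3–B bond by stereoretentive oxidation.
3. Key step, 8 ⇐ 4 + 7: the C3–C4 bond and the C3 stereocentre are made together by lithiation–borylation. sBuLi/(+)-sparteine removes one enantiotopic H of an O–CH2 group, a boronate forms, and a 1,2-metallate shift follows. No carbonyl addition, ketone reduction or epoxide is used.
4. 7 ⇐ 5 + 6 by E-selective cross-metathesis. 4 ⇐ 1 by silylation, reduction and carbamoylation.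
5. No ring is formed. Both arenes are purchased and the target is acyclic.

Assumptions: CIP analysis of the given SMILES gives (3R,6E), with priorities OAc > CH2CH2Ar > CH2CH2CH=CHAr' > H. Compounds 1, 5, 6 and (+)-sparteine are treated as catalogue chemicals. Reagents listed under "Reagents that add atoms" are commercial and are not numbered.

## Route

**Step 1**
Reactants: 1, 3-(3,4-dihydroxyphenyl)propanoic acid
Product: 2, triisopropylsilyl 3-[3,4-bis(triisopropylsilyloxy)phenyl]propanoate
Conditions: TIPSCl (3.6 equiv), imidazole (7.5 equiv), DMAP (cat.), DMF, rt → 45 °C, 16 h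
Reagents that add atoms: triisopropylsilyl chloride, CC(C)[Si](Cl)(C(C)C)C(C)C
Why: Imidazole-promoted O-silylation caps both phenols and the acid, and TIPS is chosen because aryl TIPS ethers resist sBuLi at −78 °C and mildly basic peroxide far better than TBS.

**Step 2**
Reactants: 2
Product: 3, 3-[3,4-bis(triisopropylsilyloxy)phenyl]propan-1-ol
Conditions: LiAlH4 (1.5 equiv), THF, 0 °C → rt, 2 h; Rochelle salt work-up
Reagents that add atoms: none
Why: Hydride reduction of the silyl ester gives the primary alcohol (any free acid from partial hydrolysis converges on the same product), and the aryl TIPS ethers are inert.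

**Step 3**
Reactants: 3
Product: 4, 3-[3,4-bis(triisopropylsilyloxy)phenyl]propyl N,N-diisopropylcarbamate
Conditions: iPr2NCOCl (1.3 equiv), Et3N (1.5 equiv), CH2Cl2, reflux, 24 h
Reagents that add atoms: N,N-diisopropylcarbamoyl chloride, CC(C)N(C(C)C)C(=O)Cl
Why: O-carbamoylation installs the Hoppe carbamate, which later serves as the directing group for α-lithiation and as the leaving group in the 1,2-shift.

**Step 4**
Reactants: 5, tert-butyldimethyl(4-vinylphenoxy)silane (2.0 equiv); 6, 2-(but-3-en-1-yl)-4,4,5,5-tetramethyl-1,3,2-dioxaborolane (1.0 equiv)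
Product: 7, 2-[(3E)-4-(4-tert-butyldimethylsilyloxyphenyl)but-3-en-1-yl]-4,4,5,5-tetramethyl-1,3,2-dioxaborolane
Conditions: Grubbs II (3 mol %), 1,4-benzoquinone (10 mol %), CH2Cl2, 40 °C, 12 h (–C2H4)
Reagents that add atoms: none (both partners are listed reactants)
Why: Olefin cross-metathesis of an unhindered terminal alkene with a styrene gives the conjugated E-alkene under thermodynamic control (typically >20:1), and benzoquinone suppresses Ru–H isomerisation to the allylboronate.

**Step 5 (key step)**
Reactants: 4 (1.0 equiv); 7 (1.4 equiv)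
Product: 8, 2-[(3R,6E)-1-[3,4-bis(triisopropylsilyloxy)phenyl]-7-(4-tert-butyldimethylsilyloxyphenyl)hept-6-en-3-yl]-4,4,5,5-tetramethyl-1,3,2-dioxaborolane
Conditions: 4, (+)-sparteine (1.3 equiv), sBuLi (1.3 equiv), Et2O, −78 °C, 5 h; 7 in Et2O, −78 °C, 1 h; MgBr2·OEt2 (2 equiv), −78 °C → reflux, 16 h
Reagents that add atoms: none
Why: In this Hoppe asymmetric deprotonation / lithiation–borylation (Matteson-type 1,2-metallate rearrangement), sBuLi·(+)-sparteine removes the pro-R α-oxy hydrogen of 4 to give the configurationally stable (R)-lithiocarbamate, 7 borylates it with retention, and the Mg(II)-promoted anti-periplanar 1,2-shift of the homoallyl group expels OCb with inversion, so C3–C4 and (R)-C3 form together (≥95:5 er expected, as for other 3-arylpropyl carbamates), while the styrene is spared because boronate formation at −78 °C far outpaces carbolithiation or allylic deprotonation.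

**Step 6** (can be telescoped with Step 5)
Reactants: 8
Product: 9, (3R,6E)-1-[3,4-bis(triisopropylsilyloxy)phenyl]-7-(4-tert-butyldimethylsilyloxyphenyl)hept-6-en-3-ol
Conditions: NaBO3·4H2O (5 equiv), THF/H2O 1:1, 0 °C → rt, 3 h
Reagents that add atoms: sodium perborate tetrahydrate, B(=O)O[O-].O.O.O.O.[Na+]
Why: Boronate oxidation proceeds by a stereoretentive 1,2-shift of carbon from B to O, so (R) is kept, the nucleophilic peroxide leaves the styrene untouched, the mild pH (about 9.5) is chosen to preserve the phenolic silyl ethers, and excess 7 becomes a polar primary alcohol that is easily removed.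

**Step 7**
Reactants: 9
Product: 10, (3R,6E)-1-[3,4-bis(triisopropylsilyloxy)phenyl]-7-(4-tert-butyldimethylsilyloxyphenyl)hept-6-en-3-yl acetate
Conditions: Ac2O (2 equiv), Et3N (3 equiv), DMAP (0.1 equiv), CH2Cl2, 0 °C → rt, 2 h
Reagents that add atoms: acetic anhydride, CC(=O)OC(C)=O
Why: DMAP-catalysed O-acylation of the only free hydroxyl does not touch the C3–O bond, so the configuration is retained.

**Step 8**
Reactants: 10
Product: 11, (3R,6E)-1-(3,4-dihydroxyphenyl)-7-(4-hydroxyphenyl)hept-6-en-3-yl acetate (target)
Conditions: TBAF (3.6 equiv) premixed with AcOH (4.0 equiv), THF, 0 °C, 1 h, under Ar; pH 6 buffer work-up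
Reagents that add atoms: none
Why: Fluoride desilylation cleaves aryl silyl ethers within minutes because phenoxide is a good leaving group, and the AcOH buffer prevents phenoxide-mediated acetate transfer or hydrolysis and catechol autoxidation, leaving the secondary acetate, the E-alkene and C3 untouched.

## Compound list
1 | 3-(3,4-dihydroxyphenyl)propanoic acid | OC(=O)CCc1ccc(O)c(O)c1 | starting material
2 | triisopropylsilyl 3-[3,4-bis(triisopropylsilyloxy)phenyl]propanoate | CC(C)[Si](OC(=O)CCc1ccc(O[Si](C(C)C)(C(C)C)C(C)C)c(O[Si](C(C)C)(C(C)C)C(C)C)c1)(C(C)C)C(C)C | intermediate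
3 | 3-[3,4-bis(triisopropylsilyloxy)phenyl]propan-1-ol | OCCCc1ccc(O[Si](C(C)C)(C(C)C)C(C)C)c(O[Si](C(C)C)(C(C)C)C(C)C)c1 | intermediate
4 | 3-[3,4-bis(triisopropylsilyloxy)phenyl]propyl N,N-diisopropylcarbamate | CC(C)N(C(C)C)C(=O)OCCCc1ccc(O[Si](C(C)C)(C(C)C)C(C)C)c(O[Si](C(C)C)(C(C)C)C(C)C)c1 | intermediate
5 | tert-butyldimethyl(4-vinylphenoxy)silane | C=Cc1ccc(O[Si](C)(C)C(C)(C)C)cc1 | starting material
6 | 2-(but-3-en-1-yl)-4,4,5,5-tetramethyl-1,3,2-dioxaborolane | C=CCCB1OC(C)(C)C(C)(C)O1 | starting material
7 | 2-[(3E)-4-(4-tert-butyldimethylsilyloxyphenyl)but-3-en-1-yl]-4,4,5,5-tetramethyl-1,3,2-dioxaborolane | CC1(C)OB(CC/C=C/c2ccc(O[Si](C)(C)C(C)(C)C)cc2)OC1(C)C | intermediate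
8 | (3R,6E) secondary pinacol boronic ester, Bpin at C3 of the fully silylated diarylheptene | CC1(C)OB(OC1(C)C)[C@H](CC/C=C/c2ccc(O[Si](C)(C)C(C)(C)C)cc2)CCc3ccc(O[Si](C(C)C)(C(C)C)C(C)C)c(O[Si](C(C)C)(C(C)C)C(C)C)c3 | intermediate
9 | (3R,6E)-1-[3,4-bis(triisopropylsilyloxy)phenyl]-7-(4-tert-butyldimethylsilyloxyphenyl)hept-6-en-3-ol | O[C@H](CC/C=C/c1ccc(O[Si](C)(C)C(C)(C)C)cc1)CCc2ccc(O[Si](C(C)C)(C(C)C)C(C)C)c(O[Si](C(C)C)(C(C)C)C(C)C)c2 | intermediate
10 | (3R,6E)-1-[3,4-bis(triisopropylsilyloxy)phenyl]-7-(4-tert-butyldimethylsilyloxyphenyl)hept-6-en-3-yl acetate | CC(=O)O[C@H](CC/C=C/c1ccc(O[Si](C)(C)C(C)(C)C)cc1)CCc2ccc(O[Si](C(C)C)(C(C)C)C(C)C)c(O[Si](C(C)C)(C(C)C)C(C)C)c2 | intermediate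
11 | (3R,6E)-1-(3,4-dihydroxyphenyl)-7-(4-hydroxyphenyl)hept-6-en-3-yl acetate | CC(=O)O[C@H](CC/C=C/c1ccc(O)cc1)CCc1ccc(O)c(O)c1 | target

## Step count
- Total steps: 8, or 7 operations if Steps 5 and 6 are telescoped.
- Longest linear sequence: 7 (Steps 1, 2, 3, 5, 6, 7, 8), or 6 if telescoped.

## Three steps most likely to fail
1. **Step 5.** Possible failures are competing aryl or benzylic lithiation of the silylated catechol, a sluggish 1,2-shift, and er below 95:5.
   Fallback: abandon the carbenoid.
   - Oxidise 3 to the aldehyde and convert it to the terminal epoxide by Corey–Chaykovsky methylenation.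
   - Resolve by hydrolytic kinetic resolution with (salen)Co to the (S)-epoxide.
   - Open with allylMgBr/CuI to give (R)-1-arylhept-6-en-3-ol.
   - Acetylate, then attach the aryl terminus by cross-metathesis with 5.
2. **Step 4.** Possible failures are homodimerisation to the stilbene, alkene migration to the allylboronate, and low conversion.
   Fallback: build the boron partner without metathesis.
   - Run a Horner–Wadsworth–Emmons reaction of 4-(tert-butyldimethylsilyloxy)benzaldehyde with diethyl allylphosphonate to give the (E)-1-aryl-1,3-butadiene.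
   - Hydroborate the terminal vinyl group selectively with 9-BBN.
   - Use the resulting B-homoallyl-9-BBN directly in Step 5. Borane ate complexes migrate on warming without MgBr2 and oxidise more easily.
3. **Step 6.** Perborate oxidation of the hindered, lipophilic boronate may be slow, and the phenolic TBS ether could erode, which would lead to an aryl acetate in Step 7.
   Fallback: change the order of events.
   - Perform Step 5 on 4 with commercial 6 itself.
   - Oxidise and acetylate the terminal-alkene product.
   - Install the 4-silyloxystyryl end last by cross-metathesis with 5, so the TBS ether never meets organolithium, MgBr2 or peroxide.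
   - Finish with the same fluoride deprotection.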